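## Retrosynthetic overview

1. Target ⇐ last-step C3'–C4' dehydrogenation and C5' hydroxylation of the saturated NH β-keto lactam cyclophane.
2. 13-membered ring ⇐ Ullmann-type macro-etherification between the ring-B secondary alcohol and an aryl iodide (key ring closure).
3. Seco compound ⇐ Claisen-type acylation of an L-phenylalanine-derived N-Boc lactam enolate by a tetracyclic γ-lactone (fragment union).
4. Rings B and C (plus the lactone) ⇐ one endo intramolecular Diels–Alder reaction of a butenolide/triene tethered on ring A; the triene and butenolide come from a formyl ylide, allyldiphenylphosphine oxide and methyl propiolate.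
5. Ring A ⇐ organocatalytic Diels–Alder reaction of 2-methylpentadiene with ethyl 4-oxobutenoate. Ring order: A, then B + C, then the macrocycle, then the pyrrolinone oxidation level.

Labels used in names: ring A = trimethylcyclohexane, ring B = cyclopentane, ring C = cyclohexene; C-a = ring-C carbon bearing vinyl; C-d/C-e = B/C fusion carbons; C-f = ring-B carbon bearing oxygen; C-g = ring-C carbon bearing the carbonyl substituent; C3', C4', C5' = lactam carbons (C5' carries the benzylic CH2).

Assumption: ethyl (E)-4-oxobut-2-enoate, (E)-2-methylpenta-1,3-diene, (S,S)-ProPhenol and the first-generation MacMillan imidazolidinone are purchased.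

## Route

Step 1
Reactants: 1 L-phenylalanine
Product: 2 4-iodo-L-phenylalanine
Conditions: I2, NaIO3, H2SO4, AcOH, 70 °C
Reagents that add atoms: iodine (II); sodium iodate ([Na+].[O-]I(=O)=O)
Why: Electrophilic aromatic iodination goes para to the alkyl chain of the protonated amino acid and leaves the α-stereocentre untouched.

Step 2
Reactants: 2 4-iodo-L-phenylalanine
Product: 3 N-Boc-4-iodo-L-phenylalanine
Conditions: Boc2O, NaOH, dioxane/H2O, rt; HCl work-up
Reagents that add atoms: di-tert-butyl dicarbonate (CC(C)(C)OC(=O)OC(=O)OC(C)(C)C)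
Why: Schotten–Baumann N-acylation gives the carbamate without touching the stereocentre or the aryl iodide.

Step 3
Reactants: 3 N-Boc-4-iodo-L-phenylalanine; 4 Meldrum's acid
Product: 5 tert-butyl N-[(2S)-1-(2,2-dimethyl-4,6-dioxo-1,3-dioxan-5-ylidene)-1-hydroxy-3-(4-iodophenyl)propan-2-yl]carbamate
Conditions: EDC·HCl, DMAP, CH2Cl2, 0 °C → rt
Reagents that add atoms: none
Why: Carbodiimide/DMAP (Steglich-type) C-acylation of the acidic Meldrum's acid methylene gives the enolised acyl Meldrum's acid without racemisation.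

Step 4
Reactants: 5 acyl Meldrum's acid
Product: 6 tert-butyl N-[(2R)-1-(2,2-dimethyl-4,6-dioxo-1,3-dioxan-5-yl)-3-(4-iodophenyl)propan-2-yl]carbamate
Conditions: NaBH4, AcOH, CH2Cl2, 0 °C → rt
Reagents that add atoms: none
Why: Borohydride reduction in acetic acid (reduction, dehydration to the alkylidene Meldrum's acid, conjugate reduction) deoxygenates the enol carbon to CH2 while carbamate and aryl iodide survive.

Step 5
Reactants: 6 reduced Meldrum's adduct
Product: 7 tert-butyl (2R)-2-[(4-iodophenyl)methyl]-5-oxopyrrolidine-1-carboxylate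
Conditions: toluene, 110 °C
Reagents that add atoms: none
Why: Thermal intramolecular N-acylation by the Meldrum's acid unit followed by decarboxylation closes the γ-lactam, the stereocentre being a spectator whose descriptor changes only by priority.

Step 6
Reactants: 8 chlorodiphenylphosphine; 9 allyl alcohol
Product: 11 allyldiphenylphosphine oxide, via allyl diphenylphosphinite 10 (not isolated)
Conditions: pyridine, Et2O, 0 °C → rt; then neat, 150 °C
Reagents that add atoms: none
Why: O-phosphinylation of the alcohol followed by thermal [2,3]-sigmatropic (Arbuzov-type) rearrangement of the allyl phosphinite gives the phosphine oxide.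

Step 7
Reactants: 12 ethyltriphenylphosphonium bromide; 13 ethyl formate
Product: 15 2-(triphenylphosphoranylidene)propanal, via ethylidenetriphenylphosphorane 14 (not isolated)
Conditions: KOt-Bu, THF, 0 °C; then 13, 0 °C → rt
Reagents that add atoms: none
Why: Ylide formation and C-formylation by the formate ester (the released ethoxide completes the proton transfer) give the stabilised formyl ylide.

Step 8
Reactants: 16 (E)-2-methylpenta-1,3-diene; 17 ethyl (E)-4-oxobut-2-enoate
Product: 19 ethyl (1S,5S,6S)-6-(dimethoxymethyl)-3,5-dimethylcyclohex-3-ene-1-carboxylate, via formyl ester 18 (not isolated)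
Conditions: (5S)-5-benzyl-2,2,3-trimethylimidazolidin-4-one·HCl (first-generation MacMillan catalyst, 20 mol %), MeNO2/H2O 19:1, 0 °C → rt; then HC(OMe)3, MeOH, TsOH (cat.)
Reagents that add atoms: trimethyl orthoformate (COC(OC)OC)
Why: In this iminium-catalysed enantioselective Diels–Alder reaction the aldehyde α-carbon bonds to the methyl-bearing diene terminus, the catalyst benzyl group exposes the Si face of that carbon and the endo transition state places the ring methyl cis to the formyl group, which is then masked in situ by acid-catalysed acetalisation.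

Step 9
Reactants: 19 acetal ester
Product: 20 ethyl (1R,5S,6S)-6-(dimethoxymethyl)-1,3,5-trimethylcyclohex-3-ene-1-carboxylate
Conditions: LiN(i-Pr)2, THF, −78 °C; MeI, DMPU, −78 → −20 °C
Reagents that add atoms: iodomethane (CI)
Why: In this ester enolate alkylation the vicinal dimethoxymethyl group (pseudoaxial to avoid allylic strain) and the neighbouring ring methyl shield one face, so methyl iodide enters trans to both and sets the quaternary centre.

Step 10
Reactants: 20 methylated ester
Product: 21 ethyl (1R,2S,3S,5R)-2-(dimethoxymethyl)-1,3,5-trimethylcyclohexane-1-carboxylate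
Conditions: H2 (4 atm), 10% Pd/C, EtOAc, rt
Reagents that add atoms: none
Why: Heterogeneous syn-hydrogenation delivers hydrogen to the alkene face opposite the axial dimethoxymethyl group and the allylic methyl, so the new methyl-bearing centre ends cis to the existing secondary methyl (minor epimer removed by chromatography).

Step 11
Reactants: 21 saturated ester
Product: 22 [(1R,2S,3S,5R)-2-(dimethoxymethyl)-1,3,5-trimethylcyclohexyl]methanol
Conditions: LiAlH4, THF, 0 °C → rt
Reagents that add atoms: none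
Why: Hydride reduction of the neopentyl ester gives the primary alcohol and leaves the acetal untouched.

Step 12
Reactants: 22 neopentyl alcohol; 15 2-(triphenylphosphoranylidene)propanal
Product: 24 (2E)-3-[(1S,2S,3S,5R)-2-(dimethoxymethyl)-1,3,5-trimethylcyclohexyl]-2-methylprop-2-enal, via neopentyl aldehyde 23 (not isolated)
Conditions: Dess–Martin periodinane, NaHCO3, CH2Cl2, rt; filter, concentrate; then 15, toluene, 110 °C
Reagents that add atoms: none
Why: Dess–Martin oxidation to the non-enolisable aldehyde followed by Wittig olefination by the stabilised formyl ylide gives the (E)-2-methyl enal selectively.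

Step 13
Reactants: 24 enal; 11 allyldiphenylphosphine oxide
Product: 25 (1S,2S,3S,5R)-2-(dimethoxymethyl)-1,3,5-trimethyl-1-[(1E,3E)-2-methylhexa-1,3,5-trien-1-yl]cyclohexane
Conditions: n-BuLi, THF/HMPA, −78 °C → rt
Reagents that add atoms: none
Why: Horner–Wittig olefination by the lithiated allylphosphine oxide in the presence of HMPA (Yamamoto diene synthesis) adds 1,2 to the enal and eliminates to the (E)-diene, completing the (E,E)-triene.

Step 14
Reactants: 25 triene acetal
Product: 27 (1R,2S,4R,6S)-2,4,6-trimethyl-2-[(1E,3E)-2-methylhexa-1,3,5-trien-1-yl]cyclohexane-1-carbaldehyde, via cis aldehyde 26 (not isolated)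
Conditions: oxalic acid, THF/H2O, 40 °C; then DBU, CH2Cl2, rt
Reagents that add atoms: water (O)
Why: Mild acetal hydrolysis followed by base-mediated epimerisation through the enol moves the formyl group to the thermodynamically preferred equatorial position, trans to the trienyl group and to the adjacent methyl, which the trans A/B fusion needs.

Step 15
Reactants: 27 trans aldehyde; 28 methyl propiolate
Product: 29 methyl (4R)-4-hydroxy-4-[(1R,2S,4R,6S)-2,4,6-trimethyl-2-[(1E,3E)-2-methylhexa-1,3,5-trien-1-yl]cyclohexyl]but-2-ynoate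
Conditions: ZnMe2, (S,S)-ProPhenol (20 mol %), Ph3PO (40 mol %), toluene, 0 °C
Reagents that add atoms: none
Why: In the Trost ProPhenol dinuclear zinc alkynylation the chiral catalyst delivers the zinc acetylide to the Si face of the aldehyde (reagent control over a weak opposing Felkin bias) and sets the carbinol centre C-f.

Step 16
Reactants: 29 hydroxy ynoate
Product: 32 tetracyclic γ-lactone (rings A/B trans; B/C cis; lactone O on C-f; lactone C=O on C-g; H atoms at C-d C-e C-f C-g all cis; vinyl on C-a cis to the lactone carbonyl), via Z-hydroxy enoate 30 (not isolated), via butenolide 31 (not isolated)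
Conditions: H2 (1 atm), Pd/CaCO3 poisoned with Pb(OAc)2 (Lindlar catalyst), quinoline, EtOAc, 0 °C; filter; then toluene, BHT, 110 °C
Reagents that add atoms: none
Why: Lindlar semihydrogenation of the activated ynoate (faster than the triene on the poisoned catalyst) gives the Z-enoate, which lactonises to the butenolide, and its intramolecular Diels–Alder reaction through the endo transition state forms rings B and C cis-fused, with C-f (part of both tether and dienophile) dictating the face and hence C-a, C-d, C-e and C-g.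

Step 17
Reactants: 32 tetracyclic γ-lactone; 7 N-Boc lactam
Product: 33 seco hydroxy β-keto N-Boc lactam (C-g epimer; free OH on C-f; C3' epimers; aryl iodide)
Conditions: LiN(SiMe3)2, THF, −78 °C (7, 2.5 equiv); then 32, −78 → −20 °C; AcOH
Reagents that add atoms: none
Why: Claisen-type C-acylation of the lactam lithium enolate by the strained γ-lactone opens the lactone, frees the C-f hydroxyl and is driven by deprotonation of the β-keto lactam product.

Step 18
Reactants: 33 seco hydroxy β-keto N-Boc lactam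
Product: 34 N-Boc β-keto lactam 13-membered paracyclophane (C-g epimer)
Conditions: CuI (2 equiv), 3,4,7,8-tetramethyl-1,10-phenanthroline, Cs2CO3, 4 Å MS, toluene (1 mM), 110 °C
Reagents that add atoms: none
Why: This Ullmann-type macro-etherification couples the secondary alkoxide and the aryl iodide intramolecularly under high dilution with retention at C-f, while the β-keto lactam sits as its cesium enolate and its own C- or O-arylation is geometrically impossible.

Step 19
Reactants: 34 N-Boc cyclophane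
Product: 36 NH β-keto lactam cyclophane with the natural C-g configuration, via C-g-epimeric NH lactam 35 (not isolated)
Conditions: CF3CO2H, CH2Cl2, 0 °C; evaporate; then Et3N, MeOH, 65 °C
Reagents that add atoms: none
Why: Acidolysis removes the Boc group and amine-mediated enolisation then epimerises the ketone α-carbon C-g from the all-cis array on ring C to the thermodynamically favoured configuration trans to both neighbours.

Step 20
Reactants: 36 NH β-keto lactam cyclophane
Product: 40 target CNP0151253.2, via selenide 37 (not isolated), via selenoxide 38 (not isolated), via deoxy pyrrolinone 39 (not isolated)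
Conditions: LiN(SiMe3)2 (1.1 equiv), THF, −78 °C; PhSeCl; then 30% H2O2, pyridine, CH2Cl2, 0 °C → rt
Reagents that add atoms: hydrogen peroxide (OO)
Why: α-Selenenylation of the β-keto lactam enolate and selenoxide syn-elimination (Reich–Sharpless) install the C3'–C4' double bond, the C5'-H pyrrolinone is then hydroxylated at C5' by excess peroxide through its 2-hydroxypyrrole tautomer, and the hemiaminal centre settles in the natural configuration by ring–chain equilibration.

## Compound list

1 | L-phenylalanine | N[C@@H](Cc1ccccc1)C(=O)O | starting material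
2 | 4-iodo-L-phenylalanine | N[C@@H](Cc1ccc(I)cc1)C(=O)O | intermediate
3 | N-Boc-4-iodo-L-phenylalanine | CC(C)(C)OC(=O)N[C@@H](Cc1ccc(I)cc1)C(=O)O | intermediate
4 | Meldrum's acid (2,2-dimethyl-1,3-dioxane-4,6-dione) | CC1(C)OC(=O)CC(=O)O1 | starting material
5 | tert-butyl N-[(2S)-1-(2,2-dimethyl-4,6-dioxo-1,3-dioxan-5-ylidene)-1-hydroxy-3-(4-iodophenyl)propan-2-yl]carbamate | CC(C)(C)OC(=O)N[C@@H](Cc1ccc(I)cc1)C(O)=C1C(=O)OC(C)(C)OC1=O | intermediate
6 | tert-butyl N-[(2R)-1-(2,2-dimethyl-4,6-dioxo-1,3-dioxan-5-yl)-3-(4-iodophenyl)propan-2-yl]carbamate | CC(C)(C)OC(=O)N[C@@H](Cc1ccc(I)cc1)CC1C(=O)OC(C)(C)OC1=O | intermediate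
7 | tert-butyl (2R)-2-[(4-iodophenyl)methyl]-5-oxopyrrolidine-1-carboxylate | CC(C)(C)OC(=O)N1C(=O)CC[C@@H]1Cc1ccc(I)cc1 | intermediate
8 | chlorodiphenylphosphine | ClP(c1ccccc1)c1ccccc1 | starting material
9 | allyl alcohol | C=CCO | starting material
10 | allyl diphenylphosphinite | C=CCOP(c1ccccc1)c1ccccc1 | intermediate
11 | allyldiphenylphosphine oxide | C=CCP(=O)(c1ccccc1)c1ccccc1 | intermediate
12 | ethyltriphenylphosphonium bromide | CC[P+](c1ccccc1)(c1ccccc1)c1ccccc1.[Br-] | starting material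
13 | ethyl formate | CCOC=O | starting material
14 | ethylidenetriphenylphosphorane | CC=P(c1ccccc1)(c1ccccc1)c1ccccc1 | intermediate
15 | 2-(triphenylphosphoranylidene)propanal | CC(C=O)=P(c1ccccc1)(c1ccccc1)c1ccccc1 | intermediate
16 | (E)-2-methylpenta-1,3-diene | C=C(C)/C=C/C | starting material
17 | ethyl (E)-4-oxobut-2-enoate | CCOC(=O)/C=C/C=O | starting material
18 | ethyl (1S,5S,6S)-6-formyl-3,5-dimethylcyclohex-3-ene-1-carboxylate | O=C[C@H]1[C@@H](C)C=C(C)C[C@@H]1C(=O)OCC | intermediate
19 | ethyl (1S,5S,6S)-6-(dimethoxymethyl)-3,5-dimethylcyclohex-3-ene-1-carboxylate | COC(OC)[C@H]1[C@@H](C)C=C(C)C[C@@H]1C(=O)OCC | intermediate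
20 | ethyl (1R,5S,6S)-6-(dimethoxymethyl)-1,3,5-trimethylcyclohex-3-ene-1-carboxylate | COC(OC)[C@H]1[C@@H](C)C=C(C)C[C@]1(C(=O)OCC)C | intermediate
21 | ethyl (1R,2S,3S,5R)-2-(dimethoxymethyl)-1,3,5-trimethylcyclohexane-1-carboxylate | COC(OC)[C@H]1[C@@H](C)C[C@@H](C)C[C@]1(C(=O)OCC)C | intermediate
22 | [(1R,2S,3S,5R)-2-(dimethoxymethyl)-1,3,5-trimethylcyclohexyl]methanol | COC(OC)[C@H]1[C@@H](C)C[C@@H](C)C[C@]1(CO)C | intermediate
23 | (1R,2S,3S,5R)-2-(dimethoxymethyl)-1,3,5-trimethylcyclohexane-1-carbaldehyde | COC(OC)[C@H]1[C@@H](C)C[C@@H](C)C[C@]1(C=O)C | intermediate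
24 | (2E)-3-[(1S,2S,3S,5R)-2-(dimethoxymethyl)-1,3,5-trimethylcyclohexyl]-2-methylprop-2-enal | COC(OC)[C@H]1[C@@H](C)C[C@@H](C)C[C@]1(/C=C(C)/C=O)C | intermediate
25 | (1S,2S,3S,5R)-2-(dimethoxymethyl)-1,3,5-trimethyl-1-[(1E,3E)-2-methylhexa-1,3,5-trien-1-yl]cyclohexane | COC(OC)[C@H]1[C@@H](C)C[C@@H](C)C[C@]1(/C=C(C)/C=C/C=C)C | intermediate
26 | (1S,2S,4R,6S)-2,4,6-trimethyl-2-[(1E,3E)-2-methylhexa-1,3,5-trien-1-yl]cyclohexane-1-carbaldehyde (cis aldehyde) | O=C[C@H]1[C@@H](C)C[C@@H](C)C[C@]1(/C=C(C)/C=C/C=C)C | intermediate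
27 | (1R,2S,4R,6S)-2,4,6-trimethyl-2-[(1E,3E)-2-methylhexa-1,3,5-trien-1-yl]cyclohexane-1-carbaldehyde (trans aldehyde) | O=C[C@@H]1[C@@H](C)C[C@@H](C)C[C@]1(/C=C(C)/C=C/C=C)C | intermediate
28 | methyl propiolate | COC(=O)C#C | starting material
29 | methyl (4R)-4-hydroxy-4-[(1R,2S,4R,6S)-2,4,6-trimethyl-2-[(1E,3E)-2-methylhexa-1,3,5-trien-1-yl]cyclohexyl]but-2-ynoate | COC(=O)C#C[C@H](O)[C@@H]1[C@@H](C)C[C@@H](C)C[C@]1(/C=C(C)/C=C/C=C)C | intermediate
30 | methyl (2Z,4S)-4-hydroxy-4-[(1R,2S,4R,6S)-2,4,6-trimethyl-2-[(1E,3E)-2-methylhexa-1,3,5-trien-1-yl]cyclohexyl]but-2-enoate | COC(=O)/C=C\[C@H](O)[C@@H]1[C@@H](C)C[C@@H](C)C[C@]1(/C=C(C)/C=C/C=C)C | intermediate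
31 | (5S)-5-[(1R,2S,4R,6S)-2,4,6-trimethyl-2-[(1E,3E)-2-methylhexa-1,3,5-trien-1-yl]cyclohexyl]furan-2(5H)-one | O=C1C=C[C@H](O1)[C@@H]2[C@@H](C)C[C@@H](C)C[C@]2(/C=C(C)/C=C/C=C)C | intermediate
32 | tetracyclic γ-lactone (A/B trans; B/C cis; lactone O on C-f and C=O on C-g; vinyl on C-a) | C=C[C@H]1C=C(C)[C@@H]2[C@H]3[C@H](OC(=O)[C@@H]13)[C@@H]1[C@@H](C)C[C@@H](C)C[C@]12C | intermediate
33 | seco hydroxy β-keto N-Boc lactam (C-g epimer; free OH on C-f; aryl iodide) | CC(C)(C)OC(=O)N1C(=O)C(C[C@@H]1Cc1ccc(I)cc1)C(=O)[C@H]1[C@@H](C=C)C=C(C)[C@@H]2[C@H]1[C@H](O)[C@@H]3[C@@H](C)C[C@@H](C)C[C@@]23C | intermediate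
34 | N-Boc β-keto lactam 13-membered paracyclophane (C-g epimer) | C=C[C@H]1C=C(C)[C@@H]2[C@H]3[C@H](Oc4ccc(cc4)C[C@H]4CC(C(=O)N4C(=O)OC(C)(C)C)C(=O)[C@@H]13)[C@@H]1[C@@H](C)C[C@@H](C)C[C@]12C | intermediate
35 | NH β-keto lactam cyclophane (C-g epimer) | C=C[C@H]1C=C(C)[C@@H]2[C@H]3[C@H](Oc4ccc(cc4)C[C@H]4CC(C(=O)N4)C(=O)[C@@H]13)[C@@H]1[C@@H](C)C[C@@H](C)C[C@]12C | intermediate
36 | NH β-keto lactam cyclophane (natural C-g configuration) | C=C[C@H]1C=C(C)[C@@H]2[C@H]3[C@H](Oc4ccc(cc4)C[C@H]4CC(C(=O)N4)C(=O)[C@H]13)[C@@H]1[C@@H](C)C[C@@H](C)C[C@]12C | intermediate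
37 | C3'-phenylselanyl derivative of 36 | C=C[C@H]1C=C(C)[C@@H]2[C@H]3[C@H](Oc4ccc(cc4)C[C@H]4CC([Se]c5ccccc5)(C(=O)N4)C(=O)[C@H]13)[C@@H]1[C@@H](C)C[C@@H](C)C[C@]12C | intermediate
38 | selenoxide of 37 | C=C[C@H]1C=C(C)[C@@H]2[C@H]3[C@H](Oc4ccc(cc4)C[C@H]4CC([Se](=O)c5ccccc5)(C(=O)N4)C(=O)[C@H]13)[C@@H]1[C@@H](C)C[C@@H](C)C[C@]12C | intermediate
39 | deoxy pyrrolinone (C5'-H 3-acyl-1,5-dihydropyrrol-2-one cyclophane) | C=C[C@H]1C=C(C)[C@@H]2[C@H]3[C@H](Oc4ccc(cc4)C[C@H]4C=C(C(=O)N4)C(=O)[C@H]13)[C@@H]1[C@@H](C)C[C@@H](C)C[C@]12C | intermediate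
40 | CNP0151253.2 (5'-hydroxy-3'-acyl-3'-pyrrolin-2'-one cyclophane) | C=C[C@H]1C=C(C)[C@@H]2[C@H]3[C@H](Oc4ccc(cc4)C[C@@]4(O)C=C(C(=O)N4)C(=O)[C@H]13)[C@@H]1[C@@H](C)C[C@@H](C)C[C@]12C | target

## Step count and risks

Total step count: 20 (steps 1–5 lactam branch, step 6 phosphine oxide, step 7 ylide, steps 8–20 main line).
Longest linear sequence: 13 steps (steps 8–20, from 16 and 17 to 40), which is 13/20 of the total.

Three steps most likely to fail:

Step 15 (alkynylation). The aldehyde is flanked by a quaternary and a tertiary carbon, and the Felkin preference opposes the catalyst. Fallback, setting out from 27 and coming back at 29: add lithiated methyl propiolate (LiN(SiMe3)2, THF, −78 °C) without stereocontrol, which gives 29 together with the carbinol epimer F1. Oxidise the mixture with Dess–Martin periodinane to the ynone F2. Reduce F2 by Noyori transfer hydrogenation (RuCl(p-cymene)[(R,R)-TsDPEN], HCO2H/Et3N); hydride delivery is now matched with the Felkin preference and returns 29.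

Step 18 (macro-etherification). The ring is strained and the alcohol is hindered. Fallback, setting out from 32 (with commercial 4-fluoro-L-phenylalanine as the extra starting material) and coming back at 34:
- Nitrate 4-fluoro-L-phenylalanine (HNO3/H2SO4) to 4-fluoro-3-nitro-L-phenylalanine F3.
- Take it through the operations of steps 2–5 to the N-Boc acid F4, the acyl Meldrum's acid F5, the reduced Meldrum's adduct F6 and the fluoronitro N-Boc lactam F7.
- Acylate the enolate of F7 with 32 as in step 17 to the fluoronitro seco compound F8.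
- Close the ring by intramolecular SNAr of the alkoxide on the nitro-activated fluoroarene (K2CO3, DMF, high dilution) to the nitro cyclophane F9.
- Reduce the nitro group (Zn, NH4Cl) to the amino cyclophane F10 and remove the amino group by hydrodediazoniation (t-BuONO, DMF, 65 °C) to reach 34.

Step 20 (selenation, elimination and C5' hydroxylation in one flask). The peroxide may over-oxidise the alkenes or stop at 39. Fallback, setting out from 36 and coming back at 40: brominate C3' with N-bromosuccinimide to the C3' bromide F11. Eliminate HBr with DBU to 39 and trap it in the same flask with TBSOTf/2,6-lutidine as the 2-silyloxypyrrole F12. Oxidise F12 at C5' with dimethyldioxirane at −78 °C (Rubottom-type hydroxylation of the isolated electron-rich pyrrole) and desilylate with HF·pyridine to give 40.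

Further compounds

F1 | step 15 | carbinol epimer, methyl (4S)-4-hydroxy-4-[(1R,2S,4R,6S)-2,4,6-trimethyl-2-[(1E,3E)-2-methylhexa-1,3,5-trien-1-yl]cyclohexyl]but-2-ynoate | COC(=O)C#C[C@@H](O)[C@@H]1[C@@H](C)C[C@@H](C)C[C@]1(/C=C(C)/C=C/C=C)C
F2 | step 15 | ynone, methyl 4-oxo-4-[(1R,2S,4R,6S)-2,4,6-trimethyl-2-[(1E,3E)-2-methylhexa-1,3,5-trien-1-yl]cyclohexyl]but-2-ynoate | COC(=O)C#CC(=O)[C@@H]1[C@@H](C)C[C@@H](C)C[C@]1(/C=C(C)/C=C/C=C)C
F3 | step 18 | 4-fluoro-3-nitro-L-phenylalanine | N[C@@H](Cc1ccc(F)c(c1)[N+](=O)[O-])C(=O)O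
F4 | step 18 | N-Boc acid, N-Boc-4-fluoro-3-nitro-L-phenylalanine | CC(C)(C)OC(=O)N[C@@H](Cc1ccc(F)c(c1)[N+](=O)[O-])C(=O)O
F5 | step 18 | acyl Meldrum's acid of F4 | CC(C)(C)OC(=O)N[C@@H](Cc1ccc(F)c(c1)[N+](=O)[O-])C(O)=C1C(=O)OC(C)(C)OC1=O
F6 | step 18 | reduced Meldrum's adduct | CC(C)(C)OC(=O)N[C@@H](Cc1ccc(F)c(c1)[N+](=O)[O-])CC1C(=O)OC(C)(C)OC1=O
F7 | step 18 | fluoronitro N-Boc lactam, tert-butyl (2R)-2-[(4-fluoro-3-nitrophenyl)methyl]-5-oxopyrrolidine-1-carboxylate | CC(C)(C)OC(=O)N1C(=O)CC[C@@H]1Cc1ccc(F)c(c1)[N+](=O)[O-]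
F8 | step 18 | fluoronitro seco compound (analogue of 33) | CC(C)(C)OC(=O)N1C(=O)C(C[C@@H]1Cc1ccc(F)c(c1)[N+](=O)[O-])C(=O)[C@H]1[C@@H](C=C)C=C(C)[C@@H]2[C@H]1[C@H](O)[C@@H]3[C@@H](C)C[C@@H](C)C[C@@]23C
F9 | step 18 | nitro cyclophane (34 with NO2 ortho to the ether oxygen) | C=C[C@H]1C=C(C)[C@@H]2[C@H]3[C@H](Oc4ccc(cc4[N+](=O)[O-])C[C@H]4CC(C(=O)N4C(=O)OC(C)(C)C)C(=O)[C@@H]13)[C@@H]1[C@@H](C)C[C@@H](C)C[C@]12C
F10 | step 18 | amino cyclophane (34 with NH2 ortho to the ether oxygen) | C=C[C@H]1C=C(C)[C@@H]2[C@H]3[C@H](Oc4ccc(cc4N)C[C@H]4CC(C(=O)N4C(=O)OC(C)(C)C)C(=O)[C@@H]13)[C@@H]1[C@@H](C)C[C@@H](C)C[C@]12C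
F11 | step 20 | C3' bromide of 36 | C=C[C@H]1C=C(C)[C@@H]2[C@H]3[C@H](Oc4ccc(cc4)C[C@H]4CC(Br)(C(=O)N4)C(=O)[C@H]13)[C@@H]1[C@@H](C)C[C@@H](C)C[C@]12C
F12 | step 20 | 2-silyloxypyrrole (2-tert-butyldimethylsilyloxy-3-acyl-1H-pyrrole cyclophane) | C=C[C@H]1C=C(C)[C@@H]2[C@H]3[C@H](Oc4ccc(cc4)Cc4cc(c(O[Si](C)(C)C(C)(C)C)[nH]4)C(=O)[C@H]13)[C@@H]1[C@@H](C)C[C@@H](C)C[C@]12C
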